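## Retrosynthetic overview

1. Numbering (labdane type): ring A = C1–C5 + C10, ring B = C5–C10, C18 = formyl carbon on C4, side chain C11–C12–C13(=CH2)–C14(OH)–C15(OH)–C16 (γ-carbon of the butenolide).
2. Target ⇐ one acidic unmasking (C18 dioxolane, 14,15-acetonide) ⇐ C12–C13 by hydroboration/B-alkyl Suzuki coupling of a C9-vinyl decalin diol with a 2-bromoalkene that already carries C14–C16 and the butenolide (from L-threitol acetonide).
3. Decalin ⇐ 5α,8α-oxygen-bridged 6-ketone (reductive C5–O cleavage α to the ketone, then thermodynamic ketone reduction) ⇐ intramolecular Diels–Alder reaction of a furan that forms C5–C10 and C8–C9 at once, closing ring A and ring B together and setting C5, C8, C9 and C10.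
4. Enabling feature: in ring B the unit C5–C6(O)–C7–C8(O)(CH3) is a latent 5-methylfuran-3(2H)-one with O8 as ring oxygen. Its 3-silyloxyfuran is an electron-rich diene across C5/C8, and C9=C10 (C20 methyl, C11 as formyl) is an (E)-enal dienophile held by the tether C1–C4.
5. C4, the only stereocentre of the cyclization precursor, comes from Sharpless epoxidation and Yamamoto epoxy silyl ether rearrangement of a symmetric diene-diol made from hepta-1,6-diyne. Ring order: furan (temporary) → rings A and B in one step → butenolide delivered with the side chain.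

Key step: step 13

Remark: the target is taken in the open 6α-hydroxy-18-aldehyde form as drawn (it can equilibrate with the O6–C18 lactol); β denotes the face of the C10 methyl group; TBS = tert-butyldimethylsilyl, TBDPS = tert-butyldiphenylsilyl.

## Route

Step 1
Reactants: 1 hepta-1,6-diyne
Product: 3 (2E,7E)-3,7-dimethylnona-2,7-diene-1,9-diol, via bis-alkenylalane 2 (not isolated)
Conditions: Me3Al, Cp2ZrCl2 (cat.), CH2Cl2, rt; then n-BuLi, THF, −78 °C; (CH2O)n, −78 °C to rt
Reagents that add atoms: trimethylaluminium C[Al](C)C; formaldehyde (from paraformaldehyde) C=O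
Why: Negishi zirconium-catalysed carboalumination adds methyl and aluminium syn across each terminal alkyne with methyl at the internal carbon, which fixes both E-trisubstituted alkenes, and the derived alanate is hydroxymethylated with retention of geometry.

Step 2
Reactants: 3 (2E,7E)-3,7-dimethylnona-2,7-diene-1,9-diol
Product: 4 (2E,7E)-9-(TBDPS-oxy)-3,7-dimethylnona-2,7-dien-1-ol
Conditions: NaH (1 equiv), THF, 0 °C; TBDPSCl (1 equiv)
Reagents that add atoms: tert-butyl(chloro)diphenylsilane CC(C)(C)[Si](Cl)(c1ccccc1)c1ccccc1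
Why: Statistical monosilylation of the symmetric diol through its monosodium alkoxide (silyl ether formation) differentiates the two ends; no stereocentre is formed.

Step 3
Reactants: 4 (2E,7E)-9-(TBDPS-oxy)-3,7-dimethylnona-2,7-dien-1-ol
Product: 5 (2R,3R)-2,3-epoxy alcohol
Conditions: Ti(OiPr)4 (cat.), D-(−)-diisopropyl tartrate (cat.), t-BuOOH, 4 Å MS, CH2Cl2, −20 °C
Reagents that add atoms: tert-butyl hydroperoxide CC(C)(C)OO
Why: Sharpless asymmetric epoxidation of the free allylic alcohol with the D-tartrate catalyst should deliver oxygen to the face that gives the (2R,3R)-epoxide, while the silylated allylic alkene is not a substrate.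

Step 4
Reactants: 5 (2R,3R)-2,3-epoxy alcohol
Product: 6 (2R,3R)-epoxy TBS ether
Conditions: TBSCl, imidazole, DMF, rt
Reagents that add atoms: tert-butyl(chloro)dimethylsilane CC(C)(C)[Si](C)(C)Cl
Why: Standard silyl ether formation supplies the siloxymethyl group that serves as the migrating group in the next step.

Step 5
Reactants: 6 (2R,3R)-epoxy TBS ether
Product: 7 (2R,6E)-8-(TBDPS-oxy)-2-(TBS-oxymethyl)-2,6-dimethyloct-6-enal
Conditions: MeAl(OAr)2 (Ar = 4-bromo-2,6-di-tert-butylphenyl; 2 equiv), CH2Cl2, −78 °C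
Reagents that add atoms: none
Why: Yamamoto epoxy silyl ether rearrangement (a semipinacol-type 1,2-shift): the bulky aluminium Lewis acid opens the epoxide at its tertiary carbon and the siloxymethyl group migrates anti to the breaking C–O bond, so the epoxide chirality is relayed with inversion into the quaternary centre C4 (R) and the former epoxide CH becomes the aldehyde carbon C18.

Step 6
Reactants: 7 (2R,6E)-8-(TBDPS-oxy)-2-(TBS-oxymethyl)-2,6-dimethyloct-6-enal
Product: 9 (2R,6E)-8-(TBDPS-oxy)-2-(1,3-dioxolan-2-yl)-2,6-dimethyloct-6-en-1-ol, via TBS dioxolane 8 (not isolated)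
Conditions: TMSOCH2CH2OTMS, TMSOTf (cat.), CH2Cl2, −78 °C; then HF·pyridine, pyridine, THF, 0 °C
Reagents that add atoms: 1,2-bis(trimethylsilyloxy)ethane C[Si](C)(C)OCCO[Si](C)(C)C
Why: Noyori acetalization masks the hindered aldehyde (C18) as a dioxolane under aprotic conditions, and buffered hydrogen fluoride then cleaves the primary TBS ether much faster than the TBDPS ether (selective desilylation).

Step 7
Reactants: 9 (2R,6E)-8-(TBDPS-oxy)-2-(1,3-dioxolan-2-yl)-2,6-dimethyloct-6-en-1-ol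
Product: 10 (2R,6E)-8-(TBDPS-oxy)-2-(1,3-dioxolan-2-yl)-2,6-dimethyloct-6-enal
Conditions: Dess–Martin periodinane, CH2Cl2, rt
Reagents that add atoms: none
Why: Dess–Martin oxidation gives the neopentyl aldehyde (future C5), which has no α-hydrogen and can neither epimerize nor eliminate.

Step 8
Reactants: 10 (2R,6E)-8-(TBDPS-oxy)-2-(1,3-dioxolan-2-yl)-2,6-dimethyloct-6-enal
Product: 11 (4R,8E)-10-(TBDPS-oxy)-4-(1,3-dioxolan-2-yl)-4,8-dimethyldec-8-en-1-yn-3-ol (both C3 epimers)
Conditions: HC≡CMgBr, THF, −78 to 0 °C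
Reagents that add atoms: ethynylmagnesium bromide C#C[Mg]Br
Why: Grignard addition of the acetylide to the aldehyde; the new carbinol centre forms without control, which is harmless because this carbon becomes sp2 in the furan.

Step 9
Reactants: 11 (4R,8E)-10-(TBDPS-oxy)-4-(1,3-dioxolan-2-yl)-4,8-dimethyldec-8-en-1-yn-3-ol
Product: 12 (6R,10E)-12-(TBDPS-oxy)-6-(1,3-dioxolan-2-yl)-5-hydroxy-6,10-dimethyldodec-10-en-3-yn-2-one (both C5 epimers)
Conditions: n-BuLi (2.2 equiv), THF, −78 °C; then MeC(O)N(OMe)Me, −78 to 0 °C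
Reagents that add atoms: N-methoxy-N-methylacetamide CC(=O)N(C)OC
Why: Weinreb ketone synthesis on the alkoxide–acetylide dianion gives the ynone, the chelated tetrahedral intermediate preventing over-addition.

Step 10
Reactants: 12 (6R,10E)-12-(TBDPS-oxy)-6-(1,3-dioxolan-2-yl)-5-hydroxy-6,10-dimethyldodec-10-en-3-yn-2-one
Product: 14 2-[(2R,6E)-8-(TBDPS-oxy)-2-(1,3-dioxolan-2-yl)-6-methyloct-6-en-2-yl]-5-methylfuran-3(2H)-one, via enaminone 13 (not isolated)
Conditions: Et2NH, EtOH, rt; then AcOH/H2O/THF, rt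
Reagents that add atoms: water O
Why: Conjugate (aza-Michael) addition of diethylamine to the ynone, hydrolysis of the enaminone to the 1,3-diketone and cyclodehydration by the neighbouring hydroxyl give the 3(2H)-furanone (classical furanone synthesis from 4-hydroxy-2-ynones); the ring CH stereocentre is labile and irrelevant.

Step 11
Reactants: 14 2-[(2R,6E)-8-(TBDPS-oxy)-2-(1,3-dioxolan-2-yl)-6-methyloct-6-en-2-yl]-5-methylfuran-3(2H)-one
Product: 15 2-[(2R,6E)-2-(1,3-dioxolan-2-yl)-8-hydroxy-6-methyloct-6-en-2-yl]-5-methylfuran-3(2H)-one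
Conditions: Bu4NF, AcOH, THF, rt
Reagents that add atoms: none
Why: Fluoride-mediated desilylation buffered by acetic acid frees the allylic alcohol without opening the furanone.

Step 12
Reactants: 15 2-[(2R,6E)-2-(1,3-dioxolan-2-yl)-8-hydroxy-6-methyloct-6-en-2-yl]-5-methylfuran-3(2H)-one
Product: 16 (2E,7R)-7-(1,3-dioxolan-2-yl)-3-methyl-7-(5-methyl-3-oxo-2,3-dihydrofuran-2-yl)oct-2-enal
Conditions: MnO2, CH2Cl2, rt
Reagents that add atoms: none
Why: Manganese dioxide oxidizes only the allylic alcohol and keeps the E-geometry, unveiling the enal dienophile immediately before use.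

Step 13
Reactants: 16 (2E,7R)-7-(1,3-dioxolan-2-yl)-3-methyl-7-(5-methyl-3-oxo-2,3-dihydrofuran-2-yl)oct-2-enal
Product: 19 oxygen-bridged keto aldehyde (5α,8α-epoxy-6-oxo-9β-formyl decalin), via silyloxyfuran 17 (not isolated), via silyl enol ether 18 (not isolated)
Conditions: TBSOTf, Et3N, CH2Cl2, −78 to 0 °C; then PhMe, 90 °C; then 1 M HCl aq, THF, 0 °C
Reagents that add atoms: none
Why: O-Silylation of the furanone at its only aromatizing enolization site gives 3-silyloxyfuran 17, whose diene termini C5 and C8 add suprafacially to the tethered (E)-enal C10=C9 in a concerted, asynchronous normal-demand [4+2] cycloaddition (C5–C10 leading, C8–C9 completing ring B), and acid hydrolysis of silyl enol ether 18 to ketone 19 removes the alkene needed for cycloreversion. The closest known reaction type is the intramolecular Diels–Alder reaction of furans, here with a 3-oxygenated furan of Danishefsky-diene polarity matched to the enal (nucleophilic C5 to the β-carbon C10). Ring A closes through the tether C4–C1 in a chair-like six-membered array with the tether exo (syn to the oxygen bridge), and ring B closes as the new cyclohexene, held as a boat by the furan oxygen. C5 and C8 are set by suprafacial addition to the furan, C10 by the exo-tether geometry (methyl anti to the bridge), C9 by the E-geometry of the enal together with the endo formyl group, and all four relative to C4 by the furan face that is attacked. The step needs facial selectivity and a favourable equilibrium: only the C4 rotamer with methyl next to the 3-silyloxy group (and 1,3-diaxial to the incoming C10 methyl) and the branched dioxolanyl group on the face away from the dienophile avoids allylic 1,3-strain, the fully substituted C4 favours closure, and the hydrolysis makes the adduct irreversible.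

Step 14
Reactants: 19 oxygen-bridged keto aldehyde
Product: 20 oxygen-bridged 9β-vinyl ketone
Conditions: Zn, CH2I2, Ti(OiPr)4, THF, rt
Reagents that add atoms: diiodomethane ICI
Why: Takai methylenation with the gem-dizinc reagent and titanium tetraisopropoxide is selective for the aldehyde over the hindered ketone and is non-basic, so neither the C9 stereocentre nor the β-oxygen bridge is endangered.

Step 15
Reactants: 20 oxygen-bridged 9β-vinyl ketone
Product: 22 9β-vinyl-6α,8α-diol (trans-decalin), via hydroxy ketone 21 (not isolated)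
Conditions: Li, NH3 (l), THF, EtOH, −78 to −33 °C; then NH4Cl
Reagents that add atoms: none
Why: Dissolving-metal reduction first cleaves the C5–O bond α to the ketone (ketyl fragmentation), the enolate is protonated on the α-face opposite the two axial methyl groups to give the trans-decalin, and the hindered C6 ketone is then reduced under thermodynamic control to the equatorial 6α-alcohol, as is usual for ketones flanked by syn-axial methyl groups.

Step 16
Reactants: 23 (4S,5S)-2,2-dimethyl-1,3-dioxolane-4,5-dimethanol (2,3-O-isopropylidene-L-threitol)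
Product: 24 [(4S,5S)-5-(TBS-oxymethyl)-2,2-dimethyl-1,3-dioxolan-4-yl]methanol
Conditions: NaH (1 equiv), THF, 0 °C; TBSCl (1 equiv)
Reagents that add atoms: tert-butyl(chloro)dimethylsilane CC(C)(C)[Si](C)(C)Cl
Why: Monosilylation of the C2-symmetric diol through its monosodium alkoxide; either hydroxyl gives the same product.

Step 17
Reactants: 24 [(4S,5S)-5-(TBS-oxymethyl)-2,2-dimethyl-1,3-dioxolan-4-yl]methanol
Product: 25 (4R,5S)-5-(TBS-oxymethyl)-2,2-dimethyl-1,3-dioxolane-4-carbaldehyde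
Conditions: Dess–Martin periodinane, CH2Cl2, rt
Reagents that add atoms: none
Why: Dess–Martin oxidation gives the α-alkoxy aldehyde, configurationally secure as the trans-dioxolane.

Step 18
Reactants: 25 (4R,5S)-5-(TBS-oxymethyl)-2,2-dimethyl-1,3-dioxolane-4-carbaldehyde
Product: 26 (4S,5S)-4-(TBS-oxymethyl)-5-ethynyl-2,2-dimethyl-1,3-dioxolane
Conditions: MeC(O)C(N2)P(O)(OMe)2, K2CO3, MeOH, 0 °C to rt
Reagents that add atoms: dimethyl (1-diazo-2-oxopropyl)phosphonate CC(=O)C(=[N+]=[N-])P(=O)(OC)OC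
Why: Ohira–Bestmann (Seyferth–Gilbert) homologation turns the aldehyde carbon into the internal alkyne carbon (future C13) without touching the adjacent stereocentre.

Step 19
Reactants: 26 (4S,5S)-4-(TBS-oxymethyl)-5-ethynyl-2,2-dimethyl-1,3-dioxolane
Product: 28 (4S,5R)-4-(TBS-oxymethyl)-5-(1-bromoethenyl)-2,2-dimethyl-1,3-dioxolane, via alkenylborane 27 (not isolated)
Conditions: B-bromo-9-BBN, CH2Cl2, −78 to 0 °C; then AcOH, 0 °C
Reagents that add atoms: B-bromo-9-borabicyclo[3.3.1]nonane BrB1C2CCCC1CCC2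
Why: Hara–Suzuki haloboration adds B–Br syn and Markovnikov across the terminal alkyne, and protodeboration with acetic acid leaves the 2-bromo-1-alkene.

Step 20
Reactants: 28 (4S,5R)-4-(TBS-oxymethyl)-5-(1-bromoethenyl)-2,2-dimethyl-1,3-dioxolane
Product: 29 [(4S,5R)-5-(1-bromoethenyl)-2,2-dimethyl-1,3-dioxolan-4-yl]methanol
Conditions: Bu4NF, THF, 0 °C
Reagents that add atoms: none
Why: Fluoride-mediated desilylation; the acetonide and the vinyl bromide are inert.

Step 21
Reactants: 29 [(4S,5R)-5-(1-bromoethenyl)-2,2-dimethyl-1,3-dioxolan-4-yl]methanol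
Product: 30 (4R,5R)-5-(1-bromoethenyl)-2,2-dimethyl-1,3-dioxolane-4-carbaldehyde
Conditions: Dess–Martin periodinane, CH2Cl2, rt
Reagents that add atoms: none
Why: Dess–Martin oxidation to the α-alkoxy aldehyde (future C16) under non-epimerizing conditions.

Step 22
Reactants: 30 (4R,5R)-5-(1-bromoethenyl)-2,2-dimethyl-1,3-dioxolane-4-carbaldehyde
Product: 31 methyl (4R)-4-[(4S,5R)-5-(1-bromoethenyl)-2,2-dimethyl-1,3-dioxolan-4-yl]-4-hydroxybut-2-ynoate
Conditions: methyl propiolate, LiN(SiMe3)2, THF, −78 °C; ZnBr2, Et2O, −78 °C; then 30, −78 to −20 °C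
Reagents that add atoms: methyl propiolate C#CC(=O)OC
Why: Chelation-controlled (Cram-chelate) addition of the alkynylzinc bromide: zinc bridges the aldehyde oxygen and the α-oxygen of the dioxolane and the acetylide enters anti to the ring substituent, which should give the syn (threo) carbinol, (R) at C16.

Step 23
Reactants: 31 methyl (4R)-4-[(4S,5R)-5-(1-bromoethenyl)-2,2-dimethyl-1,3-dioxolan-4-yl]-4-hydroxybut-2-ynoate
Product: 33 (5R)-5-[(4S,5R)-5-(1-bromoethenyl)-2,2-dimethyl-1,3-dioxolan-4-yl]-4-methylfuran-2(5H)-one, via hydroxy enoate 32 (not isolated)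
Conditions: Me2CuLi (3 equiv), THF, −78 °C; then AcOH, −78 °C to rt
Reagents that add atoms: lithium dimethylcuprate [Li+].C[Cu-]C
Why: syn-Conjugate addition of the methyl cuprate to the ynoate gives the (Z)-γ-hydroxy enoate with the ester cis to the carbinol carbon, which lactonizes on acidic work-up to the β-methyl butenolide without touching C16.

Step 24
Reactants: 22 9β-vinyl-6α,8α-diol; 33 (5R)-5-[(4S,5R)-5-(1-bromoethenyl)-2,2-dimethyl-1,3-dioxolan-4-yl]-4-methylfuran-2(5H)-one
Product: 35 acetal-protected target (C18 dioxolane and 14,15-acetonide), via alkylborane 34 (not isolated)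
Conditions: 9-BBN (excess), THF, rt; then 33, Pd(dppf)Cl2 (cat.), AsPh3, K3PO4 aq, DMF, rt
Reagents that add atoms: none
Why: Anti-Markovnikov hydroboration of the monosubstituted alkene with 9-BBN followed by B-alkyl Suzuki–Miyaura coupling with the 2-bromoalkene forms the C12–C13 bond and installs the 1,1-disubstituted alkene directly; no stereocentre is touched.

Step 25
Reactants: 35 acetal-protected target
Product: 36 CNP0156243.1 (target)
Conditions: AcOH/H2O (4:1), 45 °C
Reagents that add atoms: water O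
Why: Acid-catalysed acetal hydrolysis removes the acetonide and the dioxolane in one operation, the latter assisted by the neighbouring 6α-hydroxyl through a transient cyclic acetal, under conditions that should leave the tertiary alcohol, the allylic alcohol and the butenolide intact.

## Compound list

1 | hepta-1,6-diyne | C#CCCCC#C | starting material
2 | (1E,6E)-1,7-bis(dimethylalumanyl)-2,6-dimethylhepta-1,6-diene | C[Al](C)/C=C(\C)CCC/C(C)=C/[Al](C)C | intermediate
3 | (2E,7E)-3,7-dimethylnona-2,7-diene-1,9-diol | OC/C=C(\C)CCC/C(C)=C/CO | intermediate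
4 | (2E,7E)-9-(tert-butyldiphenylsilyloxy)-3,7-dimethylnona-2,7-dien-1-ol | OC/C=C(\C)CCC/C(C)=C/CO[Si](c1ccccc1)(c1ccccc1)C(C)(C)C | intermediate
5 | [(2R,3R)-3-[(4E)-6-(tert-butyldiphenylsilyloxy)-4-methylhex-4-enyl]-3-methyloxiran-2-yl]methanol | OC[C@H]1O[C@]1(C)CCC/C(C)=C/CO[Si](c2ccccc2)(c2ccccc2)C(C)(C)C | intermediate
6 | TBS ether of 5, (2R,3R)-epoxide | CC(C)(C)[Si](C)(C)OC[C@H]1O[C@]1(C)CCC/C(C)=C/CO[Si](c2ccccc2)(c2ccccc2)C(C)(C)C | intermediate
7 | (2R,6E)-8-(TBDPS-oxy)-2-(TBS-oxymethyl)-2,6-dimethyloct-6-enal | CC(C)(C)[Si](c1ccccc1)(c1ccccc1)OC/C=C(\C)CCC[C@@](C)(C=O)CO[Si](C)(C)C(C)(C)C | intermediate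
8 | 2-[(2R,6E)-8-(TBDPS-oxy)-1-(TBS-oxy)-2,6-dimethyloct-6-en-2-yl]-1,3-dioxolane | CC(C)(C)[Si](c1ccccc1)(c1ccccc1)OC/C=C(\C)CCC[C@@](C)(C1OCCO1)CO[Si](C)(C)C(C)(C)C | intermediate
9 | (2R,6E)-8-(TBDPS-oxy)-2-(1,3-dioxolan-2-yl)-2,6-dimethyloct-6-en-1-ol | CC(C)(C)[Si](c1ccccc1)(c1ccccc1)OC/C=C(\C)CCC[C@@](C)(C1OCCO1)CO | intermediate
10 | (2R,6E)-8-(TBDPS-oxy)-2-(1,3-dioxolan-2-yl)-2,6-dimethyloct-6-enal | CC(C)(C)[Si](c1ccccc1)(c1ccccc1)OC/C=C(\C)CCC[C@@](C)(C1OCCO1)C=O | intermediate
11 | (4R,8E)-10-(TBDPS-oxy)-4-(1,3-dioxolan-2-yl)-4,8-dimethyldec-8-en-1-yn-3-ol, both C3 epimers | CC(C)(C)[Si](c1ccccc1)(c1ccccc1)OC/C=C(\C)CCC[C@@](C)(C1OCCO1)C(O)C#C | intermediate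
12 | (6R,10E)-12-(TBDPS-oxy)-6-(1,3-dioxolan-2-yl)-5-hydroxy-6,10-dimethyldodec-10-en-3-yn-2-one, both C5 epimers | CC(C)(C)[Si](c1ccccc1)(c1ccccc1)OC/C=C(\C)CCC[C@@](C)(C1OCCO1)C(O)C#CC(C)=O | intermediate
13 | 4-(diethylamino) enaminone adduct of 12 (alkene isomers, both C5 epimers) | CC(C)(C)[Si](c1ccccc1)(c1ccccc1)OC/C=C(\C)CCC[C@@](C)(C1OCCO1)C(O)C(=CC(C)=O)N(CC)CC | intermediate
14 | 2-[(2R,6E)-8-(TBDPS-oxy)-2-(1,3-dioxolan-2-yl)-6-methyloct-6-en-2-yl]-5-methylfuran-3(2H)-one, both ring C2 epimers | CC(C)(C)[Si](c1ccccc1)(c1ccccc1)OC/C=C(\C)CCC[C@@](C)(C1OCCO1)C1OC(C)=CC1=O | intermediate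
15 | 2-[(2R,6E)-2-(1,3-dioxolan-2-yl)-8-hydroxy-6-methyloct-6-en-2-yl]-5-methylfuran-3(2H)-one | OC/C=C(\C)CCC[C@@](C)(C1OCCO1)C1OC(C)=CC1=O | intermediate
16 | (2E,7R)-7-(1,3-dioxolan-2-yl)-3-methyl-7-(5-methyl-3-oxo-2,3-dihydrofuran-2-yl)oct-2-enal | O=C/C=C(\C)CCC[C@@](C)(C1OCCO1)C1OC(C)=CC1=O | intermediate
17 | (2E,7R)-7-[3-(tert-butyldimethylsilyloxy)-5-methylfuran-2-yl]-7-(1,3-dioxolan-2-yl)-3-methyloct-2-enal | O=C/C=C(\C)CCC[C@@](C)(C1OCCO1)c1oc(C)cc1O[Si](C)(C)C(C)(C)C | intermediate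
18 | cycloadduct silyl enol ether: 5α,8α-epoxy, C6(OTBS)=C7, 9β-CHO, 10β-CH3, 8β-CH3 (bridgehead), 4β-CH3, 4α-(1,3-dioxolan-2-yl) | O=C[C@@H]1[C@@]2(C)CCC[C@@](C)(C3OCCO3)[C@@]24O[C@]1(C)C=C4O[Si](C)(C)C(C)(C)C | intermediate
19 | oxygen-bridged keto aldehyde: 5α,8α-epoxy-6-oxo, 9β-CHO (9α-H), 10β-CH3, 8β-CH3, 4β-CH3, 4α-(1,3-dioxolan-2-yl) | O=C[C@@H]1[C@@]2(C)CCC[C@@](C)(C3OCCO3)[C@@]24O[C@]1(C)CC4=O | intermediate
20 | oxygen-bridged 9β-vinyl ketone (as 19, CHO replaced by CH=CH2) | C=C[C@@H]1[C@@]2(C)CCC[C@@](C)(C3OCCO3)[C@@]24O[C@]1(C)CC4=O | intermediate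
21 | trans-decalin hydroxy ketone: 5α-H, 6-oxo, 8α-OH, 8β-CH3, 9β-vinyl, 10β-CH3, 4β-CH3, 4α-(1,3-dioxolan-2-yl) | C=C[C@@H]1[C@@]2(C)CCC[C@@](C)(C3OCCO3)[C@@H]2C(=O)C[C@@]1(C)O | intermediate
22 | trans-decalin diol: 5α-H, 6α-OH, 8α-OH, 8β-CH3, 9β-vinyl, 10β-CH3, 4β-CH3, 4α-(1,3-dioxolan-2-yl) | C=C[C@@H]1[C@@]2(C)CCC[C@@](C)(C3OCCO3)[C@@H]2[C@@H](O)C[C@@]1(C)O | intermediate
23 | (4S,5S)-2,2-dimethyl-1,3-dioxolane-4,5-dimethanol (2,3-O-isopropylidene-L-threitol) | OC[C@@H]1OC(C)(C)O[C@H]1CO | starting material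
24 | [(4S,5S)-5-(tert-butyldimethylsilyloxymethyl)-2,2-dimethyl-1,3-dioxolan-4-yl]methanol | OC[C@@H]1OC(C)(C)O[C@H]1CO[Si](C)(C)C(C)(C)C | intermediate
25 | (4R,5S)-5-(tert-butyldimethylsilyloxymethyl)-2,2-dimethyl-1,3-dioxolane-4-carbaldehyde | O=C[C@@H]1OC(C)(C)O[C@H]1CO[Si](C)(C)C(C)(C)C | intermediate
26 | (4S,5S)-4-(tert-butyldimethylsilyloxymethyl)-5-ethynyl-2,2-dimethyl-1,3-dioxolane | C#C[C@@H]1OC(C)(C)O[C@H]1CO[Si](C)(C)C(C)(C)C | intermediate
27 | (Z)-2-bromoalkenyl-9-BBN from 26 (B and Br cis) | Br/C(=C\B1C2CCCC1CCC2)[C@@H]3OC(C)(C)O[C@H]3CO[Si](C)(C)C(C)(C)C | intermediate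
28 | (4S,5R)-4-(tert-butyldimethylsilyloxymethyl)-5-(1-bromoethenyl)-2,2-dimethyl-1,3-dioxolane | C=C(Br)[C@@H]1OC(C)(C)O[C@H]1CO[Si](C)(C)C(C)(C)C | intermediate
29 | [(4S,5R)-5-(1-bromoethenyl)-2,2-dimethyl-1,3-dioxolan-4-yl]methanol | C=C(Br)[C@@H]1OC(C)(C)O[C@H]1CO | intermediate
30 | (4R,5R)-5-(1-bromoethenyl)-2,2-dimethyl-1,3-dioxolane-4-carbaldehyde | C=C(Br)[C@@H]1OC(C)(C)O[C@H]1C=O | intermediate
31 | methyl (4R)-4-[(4S,5R)-5-(1-bromoethenyl)-2,2-dimethyl-1,3-dioxolan-4-yl]-4-hydroxybut-2-ynoate | C=C(Br)[C@@H]1OC(C)(C)O[C@H]1[C@H](O)C#CC(=O)OC | intermediate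
32 | methyl (2Z,4R)-4-[(4S,5R)-5-(1-bromoethenyl)-2,2-dimethyl-1,3-dioxolan-4-yl]-4-hydroxy-3-methylbut-2-enoate | C=C(Br)[C@@H]1OC(C)(C)O[C@H]1[C@H](O)/C(C)=C\C(=O)OC | intermediate
33 | (5R)-5-[(4S,5R)-5-(1-bromoethenyl)-2,2-dimethyl-1,3-dioxolan-4-yl]-4-methylfuran-2(5H)-one | C=C(Br)[C@@H]1OC(C)(C)O[C@H]1[C@@H]2OC(=O)C=C2C | intermediate
34 | B-alkyl-9-BBN from 22 (boron on C12) | C(CB3C4CCCC3CCC4)[C@@H]1[C@@]2(C)CCC[C@@](C)(C5OCCO5)[C@@H]2[C@@H](O)C[C@@]1(C)O | intermediate
35 | acetal-protected target: C18 as 1,3-dioxolane, 14,15-diol as acetonide, free 6α-OH and 8α-OH | C=C(CC[C@@H]1[C@@]2(C)CCC[C@@](C)(C3OCCO3)[C@@H]2[C@@H](O)C[C@@]1(C)O)[C@@H]4OC(C)(C)O[C@H]4[C@@H]5OC(=O)C=C5C | intermediate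
36 | CNP0156243.1 | C=C(CC[C@@H]1[C@@]2(C)CCC[C@@](C)(C=O)[C@@H]2[C@@H](O)C[C@@]1(C)O)[C@H](O)[C@@H](O)[C@@H]1OC(=O)C=C1C | target

## Step count and risks

Total steps: 25. Longest linear sequence: 17 (steps 1–15, 24, 25).

Steps most likely to fail:

1. Step 13. The cycloaddition onto the β,β-disubstituted enal may be slow or may revert at the temperature it needs, and discrimination of the two furan faces by C4 may be incomplete. The fallback is a stepwise anionic double Michael sequence that sets out from 16. DBU in MeCN should close ring A by Michael addition of the furanone carbanion (C5) to the enal and give the spiro furanone aldehyde F1. Pyrrolidine/AcOH (enamine activation of the aldehyde) should then close C8–C9 by intramolecular Michael addition to the furanone enone, coming back to the route at 19.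

2. Step 15. Protonation and reduction may deliver the axial 6β-alcohol instead of the equatorial one, or the β-alkoxy ketone stage may open ring B by retro-aldol cleavage. The fallback sets out from 20. SmI2 in THF/MeOH at −78 °C cleaves only the C5–O bond, and hydroxy ketone 21 is isolated. NaBH4 reduces it from the open α-face to the 6β-alcohol F2. Mitsunobu inversion (4-nitrobenzoic acid, PPh3, DIAD) gives the 6α-ester F3, and K2CO3/MeOH comes back to the route at 22.

3. Step 22. Chelate and Felkin pathways may compete, eroding facial selectivity at C16. The fallback sets out from 30. Lithium methyl propiolate without zinc gives 31 mixed with its C16 epimer F4. Dess–Martin oxidation of the mixture gives ynone F5, and reagent-controlled Midland reduction with (S)-Alpine-Borane comes back to the route at 31.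

Further compounds
F1 | step 13 | 2-[10-(1,3-dioxolan-2-yl)-2,6,10-trimethyl-4-oxo-1-oxaspiro[4.5]dec-2-en-6-yl]acetaldehyde (ring A closed, C4/C5/C10 as in 19) | O=CC[C@@]2(C)CCC[C@@](C)(C3OCCO3)[C@@]24OC(C)=CC4=O
F2 | step 15 | 6β-alcohol, C6 epimer of 22 | C=C[C@@H]1[C@@]2(C)CCC[C@@](C)(C3OCCO3)[C@@H]2[C@H](O)C[C@@]1(C)O
F3 | step 15 | 6α-(4-nitrobenzoate) of 22 | C=C[C@@H]1[C@@]2(C)CCC[C@@](C)(C3OCCO3)[C@@H]2[C@@H](OC(=O)c4ccc(cc4)[N+](=O)[O-])C[C@@]1(C)O
F4 | step 22 | methyl (4S)-4-[(4S,5R)-5-(1-bromoethenyl)-2,2-dimethyl-1,3-dioxolan-4-yl]-4-hydroxybut-2-ynoate (C16 epimer of 31) | C=C(Br)[C@@H]1OC(C)(C)O[C@H]1[C@@H](O)C#CC(=O)OC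
F5 | step 22 | methyl 4-[(4R,5R)-5-(1-bromoethenyl)-2,2-dimethyl-1,3-dioxolan-4-yl]-4-oxobut-2-ynoate | C=C(Br)[C@@H]1OC(C)(C)O[C@H]1C(=O)C#CC(=O)OC
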